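**Plan**

1. Retrosynthesis: the two benzyl ethers on the 2'- and 5'-oxygens of ring B are cut last; the flavone is then opened at O1–C2 (ring C) and at C4a–C5 (ring A) in a single operation.
2. Enabling feature: ring A (C4a, C5, C6, C7, C8, C8a) is a phloroglucinol with 5-OH, 7-OMe and the acyl carbon C4 on C4a, i.e. a folded tetraketide. C5 (as a carboxyl carbon), the C6=C7 enol ether with its methoxy group, C8 and C8a are all present in 4-methoxy-6-methylpyran-2-one, whose methyl carbon becomes C4a.
3. The pyranone ynone is cut at C4a–C4 into the lithiated pyranone and an arylpropiolic Weinreb amide. The amide goes back through C3–C4 and the alkyne to 2,5-bis(benzyloxy)-3,4-dimethoxybenzaldehyde, whose C5' oxygen comes from an Elbs oxidation of 2-demethylated 2,3,4-trimethoxybenzaldehyde.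
4. Forward order: ring B oxygenation and protection (steps 1–3), homologation to the alkyne and capture as the Weinreb ynamide (steps 4–5), union with the pyranone (step 6), ring A then ring C in one flask (step 7), debenzylation (step 8).
5. Stereochemistry: the target has no stereocentre. The only geometric requirement, C5 and C8 cis across C6=C7 in the opened chain, is inherited from the pyranone ring.

Key step: step 7

Remark: the labels O1 and C2–C8a are the flavone positions of the target and are used for the same atoms in the open-chain intermediates.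

**Route**

Step 1
Reactants: 1 2,3,4-trimethoxybenzaldehyde
Product: 2 2-hydroxy-3,4-dimethoxybenzaldehyde
Conditions: BCl3 (1.1 equiv), CH2Cl2, 0 °C to rt; then H2O
Reagents that add atoms: none
Why: Chelation-controlled Lewis acid ether cleavage, in which boron bridges the formyl oxygen and the ortho methoxy oxygen so that chloride removes only the C2 methyl group and the 3- and 4-methoxy groups stay.

Step 2
Reactants: 2 2-hydroxy-3,4-dimethoxybenzaldehyde
Product: 4 2,5-dihydroxy-3,4-dimethoxybenzaldehyde, via aryl sulfate potassium salt 3 (not isolated)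
Conditions: K2S2O8, 10% aq NaOH, 15–20 °C; then aq HCl, 80 °C, under N2
Reagents that add atoms: potassium persulfate, [K+].[K+].[O-]S(=O)(=O)OOS(=O)(=O)[O-]
Why: Elbs persulfate oxidation, in which the phenoxide attacks the peroxide oxygen through C5 (the free position para to the phenoxide oxygen) and acid hydrolysis of the aryl sulfate then releases the hydroquinone.

Step 3
Reactants: 4 2,5-dihydroxy-3,4-dimethoxybenzaldehyde; 5 benzyl bromide
Product: 6 2,5-bis(benzyloxy)-3,4-dimethoxybenzaldehyde
Conditions: BnBr (2.4 equiv in all), K2CO3 (3 equiv), DMF, 60 °C, under N2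
Reagents that add atoms: benzyl bromide (the second equivalent of 5, which supplies the second benzyl group), BrCc1ccccc1
Why: Twofold Williamson ether synthesis, one molecule of benzyl bromide per phenoxide, which masks the oxidation-prone hydroquinone and blocks the 2-oxygen that would otherwise cyclize onto the alkyne in later steps.

Step 4
Reactants: 6 2,5-bis(benzyloxy)-3,4-dimethoxybenzaldehyde
Product: 7 1,4-bis(benzyloxy)-5-(2,2-dibromoethenyl)-2,3-dimethoxybenzene
Conditions: CBr4, PPh3, CH2Cl2, 0 °C
Reagents that add atoms: carbon tetrabromide, BrC(Br)(Br)Br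
Why: Ramirez dibromo-olefination (first stage of the Corey–Fuchs homologation), a Wittig reaction of Ph3P=CBr2 formed in the flask with a non-enolizable aryl aldehyde.

Step 5
Reactants: 7 1,4-bis(benzyloxy)-5-(2,2-dibromoethenyl)-2,3-dimethoxybenzene
Product: 9 3-[2,5-bis(benzyloxy)-3,4-dimethoxyphenyl]-N-methoxy-N-methylprop-2-ynamide, via lithium arylacetylide 8 (not isolated)
Conditions: n-BuLi (2.1 equiv), THF, −78 °C; then ClC(O)N(OMe)Me, −78 to 0 °C
Reagents that add atoms: N-methoxy-N-methylcarbamoyl chloride, CON(C)C(Cl)=O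
Why: Second stage of the Corey–Fuchs reaction (bromine–lithium exchange, 1,2-shift and deprotonation) gives the lithium acetylide, and its acylation by the carbamoyl chloride gives the Weinreb ynamide directly because the N-methoxy amide resists a second addition.

Step 6
Reactants: 10 4-methoxy-6-methyl-2H-pyran-2-one; 9 3-[2,5-bis(benzyloxy)-3,4-dimethoxyphenyl]-N-methoxy-N-methylprop-2-ynamide
Product: 13 6-{4-[2,5-bis(benzyloxy)-3,4-dimethoxyphenyl]-2-oxobut-3-yn-1-yl}-4-methoxy-2H-pyran-2-one, via lithiated pyranone 11 (not isolated), via tetrahedral lithium alkoxide adduct 12 (not isolated)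
Conditions: 10 (1.3 equiv), LiN(iPr)2 (1.3 equiv), THF, −78 °C; then 9, −78 °C; quench into cold 1 M HCl
Reagents that add atoms: none
Why: Weinreb ketone synthesis in which the vinylogous enolate from deprotonation of the 6-methyl group adds to the amide carbonyl (forming C4a–C4), the chelated adduct holds until the cold acid quench so that the acidic product is never exposed to the carbanion, and the acid protonates the released amine before it can add to the ynone.

Step 7
Reactants: 13 6-{4-[2,5-bis(benzyloxy)-3,4-dimethoxyphenyl]-2-oxobut-3-yn-1-yl}-4-methoxy-2H-pyran-2-one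
Product: 16 2-[2,5-bis(benzyloxy)-3,4-dimethoxyphenyl]-5-hydroxy-7-methoxy-4H-chromen-4-one, via ring-opened dioxo enynoate ester 14 (not isolated), via dihydroxymethoxyphenyl ynone 15 (not isolated)
Conditions: Mg(OMe)2 (5 equiv), MeOH, reflux, under Ar; then 2 M aq HCl, 50 °C
Reagents that add atoms: none
Why: Proposed new method: methoxide opens the lactone of the magnesium enolate of 13 to methyl ester 14, in which C5 (the former lactone carbonyl) and C8 stay cis across the C6=C7 enol ether, and the magnesium-chelated C4/C8a β-diketonate attacks the ester through C4a in a 6-exo-trig Claisen (Dieckmann-type) condensation that closes ring A, which aromatizes by enolization to the 2,6-dihydroxy-4-methoxyphenyl ynone 15. The closest known reaction types are the Mg(OMe)2-induced recyclization of 6-(2-oxoalkyl)-4-methoxypyran-2-ones to acylphloroglucinol monomethyl ethers and the base-mediated cyclization of 2-hydroxyaryl ynones to flavones, and what is new is running both on an ynone-bearing pyranone in one flask. Ring C then closes by 6-endo-dig oxa-Michael addition of a ring A phenoxide to C2, or equivalently by 6-endo-trig addition–elimination on the β-methoxy enone formed if methanol adds first, and the warm acid finish drives any such adduct to the flavone. No stereocentre is formed. The step needs Claisen closure at C4a to win over the aldol mode (C6 onto the C4 carbonyl), relactonization and early conjugate addition to the ynone: magnesium chelation makes C4a the nucleophilic carbon and keeps the C4 carbonyl enolized, which switches the ynone off as an acceptor until C4a has lost its hydrogens on aromatization, while relactonization is reversible and the ring-derived cis geometry holds C4a next to C5. It also needs six-membered rather than five-membered (aurone) closure, which the polarization of the ynone toward C2 and the protic methoxide medium (trapping C2 as an enol ether) should secure, and since 15 is symmetrical either hydroxyl may close while the other becomes the chelated 5-OH.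

Step 8
Reactants: 16 2-[2,5-bis(benzyloxy)-3,4-dimethoxyphenyl]-5-hydroxy-7-methoxy-4H-chromen-4-one
Product: 17 2-(2,5-dihydroxy-3,4-dimethoxyphenyl)-5-hydroxy-7-methoxy-4H-chromen-4-one
Conditions: H2 (1 atm), 10% Pd/C, EtOAc/MeOH, rt; filtration and concentration under Ar
Reagents that add atoms: none
Why: Catalytic hydrogenolysis cleaves the two benzylic C–O bonds while the chelated chromone C2=C3 bond and the aryl methyl ethers are inert at one atmosphere and room temperature, and handling under argon protects the freed hydroquinone from air oxidation.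

**Compound list**

1 | 2,3,4-trimethoxybenzaldehyde | COc1ccc(C=O)c(OC)c1OC | starting material
2 | 2-hydroxy-3,4-dimethoxybenzaldehyde | COc1ccc(C=O)c(O)c1OC | intermediate
3 | potassium 5-formyl-4-hydroxy-2,3-dimethoxyphenyl sulfate | O=Cc1cc(OS(=O)(=O)[O-])c(OC)c(OC)c1O.[K+] | intermediate
4 | 2,5-dihydroxy-3,4-dimethoxybenzaldehyde | O=Cc1cc(O)c(OC)c(OC)c1O | intermediate
5 | benzyl bromide | BrCc1ccccc1 | starting material
6 | 2,5-bis(benzyloxy)-3,4-dimethoxybenzaldehyde | O=Cc1cc(OCc2ccccc2)c(OC)c(OC)c1OCc1ccccc1 | intermediate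
7 | 1,4-bis(benzyloxy)-5-(2,2-dibromoethenyl)-2,3-dimethoxybenzene | BrC(Br)=Cc1cc(OCc2ccccc2)c(OC)c(OC)c1OCc1ccccc1 | intermediate
8 | lithium [2,5-bis(benzyloxy)-3,4-dimethoxyphenyl]acetylide | [Li]C#Cc1cc(OCc2ccccc2)c(OC)c(OC)c1OCc1ccccc1 | intermediate
9 | 3-[2,5-bis(benzyloxy)-3,4-dimethoxyphenyl]-N-methoxy-N-methylprop-2-ynamide | CON(C)C(=O)C#Cc1cc(OCc2ccccc2)c(OC)c(OC)c1OCc1ccccc1 | intermediate
10 | 4-methoxy-6-methyl-2H-pyran-2-one | COc1cc(C)oc(=O)c1 | starting material
11 | [(4-methoxy-2-oxo-2H-pyran-6-yl)methyl]lithium | [Li]Cc1cc(OC)cc(=O)o1 | intermediate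
12 | lithium 4-[2,5-bis(benzyloxy)-3,4-dimethoxyphenyl]-2-[methoxy(methyl)amino]-1-(4-methoxy-2-oxo-2H-pyran-6-yl)but-3-yn-2-olate (racemic) | COc1cc(CC(O[Li])(C#Cc2cc(OCc3ccccc3)c(OC)c(OC)c2OCc2ccccc2)N(C)OC)oc(=O)c1 | intermediate
13 | 6-{4-[2,5-bis(benzyloxy)-3,4-dimethoxyphenyl]-2-oxobut-3-yn-1-yl}-4-methoxy-2H-pyran-2-one | COc1cc(CC(=O)C#Cc2cc(OCc3ccccc3)c(OC)c(OC)c2OCc2ccccc2)oc(=O)c1 | intermediate
14 | methyl (2E)-9-[2,5-bis(benzyloxy)-3,4-dimethoxyphenyl]-3-methoxy-5,7-dioxonon-2-en-8-ynoate | COC(=O)/C=C(OC)\CC(=O)CC(=O)C#Cc1cc(OCc2ccccc2)c(OC)c(OC)c1OCc1ccccc1 | intermediate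
15 | 3-[2,5-bis(benzyloxy)-3,4-dimethoxyphenyl]-1-(2,6-dihydroxy-4-methoxyphenyl)prop-2-yn-1-one | COc1cc(O)c(C(=O)C#Cc2cc(OCc3ccccc3)c(OC)c(OC)c2OCc2ccccc2)c(O)c1 | intermediate
16 | 2-[2,5-bis(benzyloxy)-3,4-dimethoxyphenyl]-5-hydroxy-7-methoxy-4H-chromen-4-one | COc1cc(O)c2c(=O)cc(-c3cc(OCc4ccccc4)c(OC)c(OC)c3OCc3ccccc3)oc2c1 | intermediate
17 | 2-(2,5-dihydroxy-3,4-dimethoxyphenyl)-5-hydroxy-7-methoxy-4H-chromen-4-one | COc1cc(O)c2c(=O)cc(-c3cc(O)c(OC)c(OC)c3O)oc2c1 | target

**Count**

Total steps: 8. Longest linear sequence: 8 steps (1 to 17); 5 and 10 enter as purchased materials.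

**Steps most likely to fail**

Step 7. Several processes could divert the cascade. The C8a enolate oxygen of the opened chain could add to the ynone before the Claisen condensation, giving a monocyclic 4-pyranone. The chain could fold in the aldol sense instead of the Claisen sense. The phenoxide could close in the five-membered (aurone) mode. The lactone could simply re-form. The fallback gives up the pyranone fold and uses the classical chalcone route. It sets out from 6 and comes back at 16. Claisen–Schmidt condensation of 6 with commercial 1-(2,6-dihydroxy-4-methoxyphenyl)ethan-1-one (KOH, EtOH, rt) should give (2E)-3-[2,5-bis(benzyloxy)-3,4-dimethoxyphenyl]-1-(2,6-dihydroxy-4-methoxyphenyl)prop-2-en-1-one F1. Oxidative cyclization of F1 with catalytic I2 in DMSO at 120 °C should then close ring C and dehydrogenate to 16.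

Step 6. The soft pyranone carbanion may add to the β-carbon of the ynamide instead of its carbonyl. The released N,O-dimethylhydroxylamine may add to the ynone during the quench. Metalation may occur partly at C3 of the pyranone. The fallback separates C–C bond formation from the ynone oxidation level. It sets out from 7 (with 10) and comes back at 13. Treatment of 7 with n-BuLi and then DMF should give 3-[2,5-bis(benzyloxy)-3,4-dimethoxyphenyl]prop-2-ynal F2. Addition of the lithiated pyranone (from 10 and LiN(iPr)2, THF, −78 °C) to this aldehyde should give racemic 6-{4-[2,5-bis(benzyloxy)-3,4-dimethoxyphenyl]-2-hydroxybut-3-yn-1-yl}-4-methoxy-2H-pyran-2-one F3. Oxidation of the propargylic alcohol with activated MnO2 in CH2Cl2 should give 13.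

Step 2. Persulfate may convert the electron-poor phenoxide only partly, may over-oxidize the aldehyde or the ring to polymeric material, and the hydroquinone may oxidize in air to the quinone during hydrolysis. The fallback introduces the C5 oxygen through a halide. It sets out from 2 and comes back at 6. Bromination para to the hydroxyl (N-bromosuccinimide, MeCN, 0 °C) should give 5-bromo-2-hydroxy-3,4-dimethoxybenzaldehyde F4. Benzylation with one equivalent of 5 (K2CO3, DMF) should give 2-(benzyloxy)-5-bromo-3,4-dimethoxybenzaldehyde F5. Miyaura borylation (B2pin2, PdCl2(dppf), KOAc, dioxane, 90 °C) should give 2-(benzyloxy)-3,4-dimethoxy-5-(4,4,5,5-tetramethyl-1,3,2-dioxaborolan-2-yl)benzaldehyde F6. Oxidation of the C–B bond (NaBO3·4H2O, THF/H2O, rt) should give 2-(benzyloxy)-5-hydroxy-3,4-dimethoxybenzaldehyde F7. A second benzylation with one equivalent of 5 (K2CO3, DMF) should give 6.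

**Further compounds**

F1 | step 7 | (2E)-3-[2,5-bis(benzyloxy)-3,4-dimethoxyphenyl]-1-(2,6-dihydroxy-4-methoxyphenyl)prop-2-en-1-one | COc1cc(O)c(C(=O)/C=C/c2cc(OCc3ccccc3)c(OC)c(OC)c2OCc2ccccc2)c(O)c1
F2 | step 6 | 3-[2,5-bis(benzyloxy)-3,4-dimethoxyphenyl]prop-2-ynal | O=CC#Cc1cc(OCc2ccccc2)c(OC)c(OC)c1OCc1ccccc1
F3 | step 6 | 6-{4-[2,5-bis(benzyloxy)-3,4-dimethoxyphenyl]-2-hydroxybut-3-yn-1-yl}-4-methoxy-2H-pyran-2-one (racemic) | COc1cc(CC(O)C#Cc2cc(OCc3ccccc3)c(OC)c(OC)c2OCc2ccccc2)oc(=O)c1
F4 | step 2 | 5-bromo-2-hydroxy-3,4-dimethoxybenzaldehyde | O=Cc1cc(Br)c(OC)c(OC)c1O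
F5 | step 2 | 2-(benzyloxy)-5-bromo-3,4-dimethoxybenzaldehyde | O=Cc1cc(Br)c(OC)c(OC)c1OCc1ccccc1
F6 | step 2 | 2-(benzyloxy)-3,4-dimethoxy-5-(4,4,5,5-tetramethyl-1,3,2-dioxaborolan-2-yl)benzaldehyde | O=Cc1cc(B2OC(C)(C)C(C)(C)O2)c(OC)c(OC)c1OCc1ccccc1
F7 | step 2 | 2-(benzyloxy)-5-hydroxy-3,4-dimethoxybenzaldehyde | O=Cc1cc(O)c(OC)c(OC)c1OCc1ccccc1
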